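**Assumption:** the target is a planar flavone with no stereocentre, so it exists as a single species and needs no enantioselective step. The sp3 centres that appear in transient intermediates are racemic and are all erased before the end.

## Retrosynthetic overview
1. The target comes from its 5,7-di-O-benzyl ether by a final hydrogenolysis; the four ring B methyl ethers are never touched.
2. Ring C (the pyranone) is the only ring built, and it is closed last by oxidative O1–C2 cyclisation of a 2'-hydroxychalcone.
3. The chalcone comes from a Claisen–Schmidt aldol condensation that joins the ring A methyl ketone to the ring B aldehyde.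
4. The ring A fragment is phloroacetophenone with two of its three hydroxyls benzylated.
5. The ring B fragment is made from 2,3,4-trimethoxybenzaldehyde by Dakin oxidation, O-methylation, bromination, then Li–Br exchange and DMF.

## Route

Step 1
Reactants: 1 2,3,4-trimethoxybenzaldehyde
Product: 3 2,3,4-trimethoxyphenol, via aryl formate 2 (not isolated)
Conditions: 30% aq H2O2 (1.3 equiv), conc. H2SO4 (cat.), MeOH, rt, 16 h
Reagents that add atoms: hydrogen peroxide, OO
Why: In this acid-catalysed Dakin (Baeyer–Villiger-type) oxidation the hydroperoxide adduct of the aldehyde rearranges by migration of the electron-rich aryl group, which has ortho and para methoxy donors, and the formate is methanolysed in the same acidic medium; no stereocentre is formed.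

Step 2
Reactants: 3 2,3,4-trimethoxyphenol
Product: 4 1,2,3,4-tetramethoxybenzene
Conditions: MeI (1.5 equiv), K2CO3 (2 equiv), acetone, reflux, 12 h
Reagents that add atoms: iodomethane, CI
Why: This is a Williamson ether synthesis in which the potassium phenolate undergoes clean SN2 O-methylation and nothing else in the molecule is nucleophilic.

Step 3
Reactants: 4 1,2,3,4-tetramethoxybenzene
Product: 5 1-bromo-2,3,4,5-tetramethoxybenzene
Conditions: NBS (1.0 equiv), MeCN, 0 °C to rt, dark, 3 h
Reagents that add atoms: N-bromosuccinimide, O=C1CCC(=O)N1Br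
Why: This is an electrophilic aromatic bromination in which the two free ring positions are symmetry-equivalent and activated by ortho and para methoxy groups, so one equivalent of NBS gives a single monobromide.

Step 4
Reactants: 5 1-bromo-2,3,4,5-tetramethoxybenzene
Product: 8 2,3,4,5-tetramethoxybenzaldehyde, via aryllithium 6 (not isolated), via lithium hemiaminal alkoxide 7 (not isolated)
Conditions: n-BuLi (1.1 equiv), THF, −78 °C, 30 min; DMF (3 equiv), −78 to 0 °C; then 1 M HCl
Reagents that add atoms: N,N-dimethylformamide, CN(C)C=O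
Why: Lithium–bromine exchange followed by Bouveault formylation fixes the regiochemistry at the bromine-bearing carbon, and the racemic tetrahedral DMF adduct survives until the acid quench, so over-addition cannot occur.

Step 5
Reactants: 9 2,4,6-trihydroxyacetophenone (phloroacetophenone, dried from its monohydrate)
Product: 10 1-[2,4-bis(benzyloxy)-6-hydroxyphenyl]ethanone
Conditions: BnBr (2.1 equiv), K2CO3 (2.2 equiv), DMF, 60 °C, 3 h
Reagents that add atoms: benzyl bromide, BrCc1ccccc1
Why: In this regioselective Williamson benzylation the hydroxyl hydrogen-bonded to the acetyl carbonyl is the least acidic and least nucleophilic, so two equivalents of BnBr cap only the para hydroxyl and one of the two equivalent ortho hydroxyls.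

Step 6
Reactants: 10 1-[2,4-bis(benzyloxy)-6-hydroxyphenyl]ethanone; 8 2,3,4,5-tetramethoxybenzaldehyde
Product: 12 (E)-1-[2,4-bis(benzyloxy)-6-hydroxyphenyl]-3-(2,3,4,5-tetramethoxyphenyl)prop-2-en-1-one, via aldol adduct 11 (not isolated)
Conditions: KOH (50% aq, 15 equiv), EtOH/THF 2:1, rt, 48 h, Ar; then cold 1 M HCl to pH 4
Reagents that add atoms: none
Why: In this Claisen–Schmidt crossed aldol condensation only ketone 10 can enolise and only aldehyde 8 is a good acceptor, the racemic aldol 11 loses water by E1cB, and the conjugated E-alkene forms under thermodynamic control.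

Step 7
Reactants: 12 (E)-1-[2,4-bis(benzyloxy)-6-hydroxyphenyl]-3-(2,3,4,5-tetramethoxyphenyl)prop-2-en-1-one
Product: 14 5,7-bis(benzyloxy)-2',3',4',5'-tetramethoxyflavone, via 3-iodoflavanone 13 (not isolated)
Conditions: I2 (10 mol %), DMSO, 125 °C, 3 h; aq Na2S2O3 wash
Reagents that add atoms: none
Why: In this iodine-catalysed oxidative cyclisation of a 2'-hydroxychalcone, iodonium activation of the enone lets the free phenol close ring C at the benzylic carbon, loss of HI from racemic iodide 13 gives the pyranone and erases both transient stereocentres, and DMSO reoxidises HI to I2.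

Step 8
Reactants: 14 5,7-bis(benzyloxy)-2',3',4',5'-tetramethoxyflavone
Product: 15 5,7-dihydroxy-2',3',4',5'-tetramethoxyflavone
Conditions: H2 (1 atm), 10% Pd/C, THF/MeOH 1:1, rt, stopped when 14 is consumed
Reagents that add atoms: none
Why: Catalytic hydrogenolysis cleaves the two benzylic C–O bonds quickly at 1 atm, while the aryl methyl ethers and the chromone C2=C3 bond are inert under these mild conditions, and the product has no stereocentre.

## Compound list
1 | 2,3,4-trimethoxybenzaldehyde | COc1ccc(C=O)c(OC)c1OC | starting material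
2 | 2,3,4-trimethoxyphenyl formate (aryl formate; not isolated) | COc1ccc(OC=O)c(OC)c1OC | intermediate
3 | 2,3,4-trimethoxyphenol | COc1ccc(O)c(OC)c1OC | intermediate
4 | 1,2,3,4-tetramethoxybenzene | COc1ccc(OC)c(OC)c1OC | intermediate
5 | 1-bromo-2,3,4,5-tetramethoxybenzene | COc1cc(Br)c(OC)c(OC)c1OC | intermediate
6 | (2,3,4,5-tetramethoxyphenyl)lithium (aryllithium; not isolated) | [Li]c1cc(OC)c(OC)c(OC)c1OC | intermediate
7 | lithium (dimethylamino)(2,3,4,5-tetramethoxyphenyl)methanolate (racemic; not isolated) | COc1cc(C([O-])N(C)C)c(OC)c(OC)c1OC.[Li+] | intermediate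
8 | 2,3,4,5-tetramethoxybenzaldehyde | COc1cc(C=O)c(OC)c(OC)c1OC | intermediate
9 | 2,4,6-trihydroxyacetophenone | CC(=O)c1c(O)cc(O)cc1O | starting material
10 | 1-[2,4-bis(benzyloxy)-6-hydroxyphenyl]ethanone | CC(=O)c1c(O)cc(OCc2ccccc2)cc1OCc1ccccc1 | intermediate
11 | 1-[2,4-bis(benzyloxy)-6-hydroxyphenyl]-3-hydroxy-3-(2,3,4,5-tetramethoxyphenyl)propan-1-one (aldol adduct; racemic; not isolated) | COc1cc(C(O)CC(=O)c2c(O)cc(OCc3ccccc3)cc2OCc2ccccc2)c(OC)c(OC)c1OC | intermediate
12 | (E)-1-[2,4-bis(benzyloxy)-6-hydroxyphenyl]-3-(2,3,4,5-tetramethoxyphenyl)prop-2-en-1-one | COc1cc(/C=C/C(=O)c2c(O)cc(OCc3ccccc3)cc2OCc2ccccc2)c(OC)c(OC)c1OC | intermediate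
13 | 5,7-bis(benzyloxy)-3-iodo-2-(2,3,4,5-tetramethoxyphenyl)chroman-4-one (3-iodoflavanone; racemic, both sp3 centres erased in the same flask; not isolated) | COc1cc(C2Oc3cc(OCc4ccccc4)cc(OCc4ccccc4)c3C(=O)C2I)c(OC)c(OC)c1OC | intermediate
14 | 5,7-bis(benzyloxy)-2',3',4',5'-tetramethoxyflavone | COc1cc(-c2cc(=O)c3c(OCc4ccccc4)cc(OCc4ccccc4)cc3o2)c(OC)c(OC)c1OC | intermediate
15 | 5,7-dihydroxy-2',3',4',5'-tetramethoxyflavone (achiral) | COc1cc(-c2cc(=O)c3c(O)cc(O)cc3o2)c(OC)c(OC)c1OC | target

## Summary
Total step count: 8.
Longest linear sequence: 7 (steps 1, 2, 3, 4, 6, 7, 8). Step 5 is the convergent ring A branch.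

## Steps most likely to fail

**Step 5 (selective dibenzylation).** The risk is a mixture of mono-, di- and tri-O-benzyl ethers together with some C-benzylated material.
- The fallback sets out from 9 and comes back at 10.
- Compound 9 is benzylated exhaustively (BnBr 4 equiv, K2CO3, DMF, 80 °C) to 1-[2,4,6-tris(benzyloxy)phenyl]ethanone F1, which needs no control of stoichiometry.
- One ortho benzyl group is then removed by chelation-directed cleavage with MgBr2·OEt2 in toluene/Et2O at reflux.
- The magnesium phenolate–carbonyl chelate formed after the first cleavage protects the second ortho ether, and acidic work-up gives 10.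

**Step 6 (Claisen–Schmidt condensation).** The risk is that the electron-rich, ortho-substituted aldehyde and the hindered phenolate-bearing ketone react slowly or stall.
- The fallback sets out from 8 (with 10) and comes back at 14, bypassing 12 and step 7.
- Aldehyde 8 is oxidised (NaClO2, NaH2PO4, 2-methyl-2-butene, t-BuOH/H2O) to 2,3,4,5-tetramethoxybenzoic acid F2.
- The acid is converted with (COCl)2 and catalytic DMF in CH2Cl2 into 2,3,4,5-tetramethoxybenzoyl chloride F3.
- The lithium dianion of 10 (LiN(SiMe3)2 3.5 equiv, THF, −78 °C) is C-acylated by the chloride in an intermolecular crossed Claisen condensation. This gives 1-[2,4-bis(benzyloxy)-6-hydroxyphenyl]-3-(2,3,4,5-tetramethoxyphenyl)propane-1,3-dione F4.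
- Cyclodehydration with catalytic p-TsOH in refluxing toluene gives 14 directly at the flavone oxidation level.

**Step 7 (I2/DMSO oxidative cyclisation).** The risks are ring iodination of the electron-rich arenes and partial loss of the 5-O-benzyl group to HI. The second is harmless, because that material also gives 15 in step 8.
- The fallback sets out from 12 and comes back at 14.
- The chalcone is closed without any oxidant by oxa-Michael addition (NaOAc, EtOH, reflux), and racemic 5,7-bis(benzyloxy)-2',3',4',5'-tetramethoxyflavanone F5 is isolated.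
- The flavanone is dehydrogenated by hydride abstraction with DDQ (1.5 equiv, dioxane, reflux) to 14. This route is free of iodine and acid.

## Further compounds
F1 | step 5 | 1-[2,4,6-tris(benzyloxy)phenyl]ethanone | CC(=O)c1c(OCc2ccccc2)cc(OCc2ccccc2)cc1OCc1ccccc1
F2 | step 6 | 2,3,4,5-tetramethoxybenzoic acid | COc1cc(C(=O)O)c(OC)c(OC)c1OC
F3 | step 6 | 2,3,4,5-tetramethoxybenzoyl chloride | COc1cc(C(=O)Cl)c(OC)c(OC)c1OC
F4 | step 6 | 1-[2,4-bis(benzyloxy)-6-hydroxyphenyl]-3-(2,3,4,5-tetramethoxyphenyl)propane-1,3-dione | COc1cc(C(=O)CC(=O)c2c(O)cc(OCc3ccccc3)cc2OCc2ccccc2)c(OC)c(OC)c1OC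
F5 | step 7 | 5,7-bis(benzyloxy)-2',3',4',5'-tetramethoxyflavanone (racemic) | COc1cc(C2CC(=O)c3c(OCc4ccccc4)cc(OCc4ccccc4)cc3O2)c(OC)c(OC)c1OC
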